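Locants run along the chain from the CHBr carbon (C1) to the CH2Cl carbon (C8). The route rests on disconnecting the C3–C4 oxirane ring together with the C2–C3 bond: a fully substituted C3 (CH3 and C2, with C5 cis to that CH3) is what results when a carbon nucleophile adds to a C3 methyl ketone holding a leaving group on C4. In one operation a silylacetylide, standing in for the unstable bromochlorovinyl carbanion, adds under Cornforth dipole control and the alkoxide expels the C4 chloride with inversion, closing the ring. The precursor is the (4R,6R,7R) α-chloro methyl ketone with its C6 hydroxyl silylated, made by enantioselective bromolactonisation and enamine-catalysed chlorination.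

Key step: step 12

Remark (assumption on the chemistry): in steps 5 and 9 the sense of induction of a known catalyst class on a new substrate cannot be fixed on paper; the catalyst antipode (pseudo-antipode) that gives the drawn configuration is used, both being available, and the sense is to be confirmed on the first batch.

Step 1
Reactants: 1 methyl 4-oxobutanoate; 2 2-(triphenylphosphoranylidene)propanal
Product: 3 methyl (4E)-5-methyl-6-oxohex-4-enoate
Conditions: PhMe, 80 °C
Reagents that add atoms: none
Why: A Wittig olefination with the formyl-stabilised ylide is under thermodynamic control at the oxaphosphetane stage and should give the trisubstituted (E)-enal, which places C5 cis to the C7 methyl as the later anti addition across C6=C7 requires.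

Step 2
Reactants: 3 methyl (4E)-5-methyl-6-oxohex-4-enoate
Product: 4 methyl (4E)-6-hydroxy-5-methylhex-4-enoate
Conditions: NaBH4, CeCl3·7H2O, MeOH, 0 °C
Reagents that add atoms: none
Why: Luche reduction (borohydride activated by the cerium salt in methanol) delivers hydride 1,2 to the enal far faster than to the saturated methyl ester and leaves the alkene geometry untouched.

Step 3
Reactants: 4 methyl (4E)-6-hydroxy-5-methylhex-4-enoate
Product: 5 methyl (4E)-6-chloro-5-methylhex-4-enoate
Conditions: NCS, Me2S, CH2Cl2, −20 → 0 °C
Reagents that add atoms: N-chlorosuccinimide, O=C1CCC(=O)N1Cl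
Why: Corey–Kim chlorination converts the primary allylic alcohol into an alkoxysulfonium salt that chloride displaces directly at C8, a substitution known to proceed without allylic transposition or E/Z scrambling.

Step 4
Reactants: 5 methyl (4E)-6-chloro-5-methylhex-4-enoate
Product: 6 (4E)-6-chloro-5-methylhex-4-enoic acid
Conditions: LiOH, THF/H2O, 0 °C; then aq. HCl to pH 3
Reagents that add atoms: lithium hydroxide, [Li+].[OH-]
Why: Saponification of the unhindered methyl ester by hydroxide is much faster than substitution at the allylic chloride at 0 °C, so short treatment and cold acidification should give the free acid needed for the halocyclisation.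

Step 5
Reactants: 6 (4E)-6-chloro-5-methylhex-4-enoic acid
Product: 7 (5R)-5-[(2R)-2-bromo-1-chloropropan-2-yl]oxolan-2-one
Conditions: NBS, (DHQD)2PHAL or its pseudo-enantiomer (DHQ)2PHAL (10 mol %, see remark), CHCl3/hexane, −40 °C
Reagents that add atoms: N-bromosuccinimide, O=C1CCC(=O)N1Br
Why: Catalytic enantioselective bromolactonisation: the alkaloid-bound bromenium donor attacks one face of the alkene and the carboxylate opens the bromonium ion anti at C6 in a 5-exo closure (attack at C7 is disfavoured by the electron-withdrawing chloromethyl group), so the E geometry fixes the C6/C7 relative configuration and the catalyst fixes the absolute (6R,7R) sense.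

Step 6
Reactants: 7 (5R)-5-[(2R)-2-bromo-1-chloropropan-2-yl]oxolan-2-one
Product: 8 (4R,5R)-5-bromo-6-chloro-4-hydroxy-N-methoxy-N,5-dimethylhexanamide
Conditions: MeNH(OMe)·HCl, AlMe3, CH2Cl2, 0 → 20 °C
Reagents that add atoms: N,O-dimethylhydroxylamine hydrochloride, CNOC.Cl
Why: Weinreb amide formation by aluminium-amide aminolysis opens the γ-lactone at the acyl carbon only, so C6 and C7 are untouched; the crude hydroxy amide is carried on at once because it can relactonise.

Step 7
Reactants: 8 (4R,5R)-5-bromo-6-chloro-4-hydroxy-N-methoxy-N,5-dimethylhexanamide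
Product: 9 (4R,5R)-5-bromo-6-chloro-N-methoxy-N,5-dimethyl-4-(triethylsilyloxy)hexanamide
Conditions: Et3SiOTf, 2,6-lutidine, CH2Cl2, −78 → 0 °C
Reagents that add atoms: triethylsilyl trifluoromethanesulfonate, CC[Si](CC)(CC)OS(=O)(=O)C(F)(F)F
Why: Silylation with the silyl triflate and a hindered pyridine base is fast even for this neopentyl-type secondary alcohol, and the triethylsilyl ether is chosen because it blocks relactonisation and any later C6 alkoxide (which would expel the C7 bromide) yet is small enough to be removed at the end under buffered fluoride.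

Step 8
Reactants: 9 (4R,5R)-5-bromo-6-chloro-N-methoxy-N,5-dimethyl-4-(triethylsilyloxy)hexanamide
Product: 10 (4R,5R)-5-bromo-6-chloro-5-methyl-4-(triethylsilyloxy)hexanal
Conditions: iBu2AlH, THF, −78 °C; aq. potassium sodium tartrate
Reagents that add atoms: none
Why: Reduction of a Weinreb amide stops at the chelated aluminium hemiaminal, which releases the aldehyde only on work-up, so over-reduction is avoided and the alkyl halides are inert at −78 °C.

Step 9
Reactants: 10 (4R,5R)-5-bromo-6-chloro-5-methyl-4-(triethylsilyloxy)hexanal
Product: 11 (2R,4R,5R)-5-bromo-2,6-dichloro-5-methyl-4-(triethylsilyloxy)hexanal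
Conditions: NCS, (2R,5R)- or (2S,5S)-2,5-diphenylpyrrolidine (10 mol %, see remark), CH2Cl2, 0 → 20 °C
Reagents that add atoms: N-chlorosuccinimide, O=C1CCC(=O)N1Cl
Why: Enamine-catalysed electrophilic α-chlorination of an unbranched aldehyde: the C2-symmetric pyrrolidine forms the (E)-enamine and shields one face towards N-chlorosuccinimide, so C4 is set as R (anti to the C6 oxygen in the zigzag chain) under catalyst control, and the configurationally labile product is used crude.

Step 10
Reactants: 11 (2R,4R,5R)-5-bromo-2,6-dichloro-5-methyl-4-(triethylsilyloxy)hexanal; 12 methylmagnesium bromide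
Product: 13 (3R,5R,6R)-6-bromo-3,7-dichloro-6-methyl-5-(triethylsilyloxy)heptan-2-ol (both C2 epimers, that is both epimers at target C3)
Conditions: Et2O, −78 °C; aq. NH4Cl
Reagents that add atoms: none
Why: Grignard 1,2-addition to the α-chloro aldehyde at −78 °C outruns enolisation and halide displacement, leaves C4 untouched, and both C3 epimers are acceptable because C3 is oxidised in the next step.

Step 11
Reactants: 13 (3R,5R,6R)-6-bromo-3,7-dichloro-6-methyl-5-(triethylsilyloxy)heptan-2-ol
Product: 14 (3R,5R,6R)-6-bromo-3,7-dichloro-6-methyl-5-(triethylsilyloxy)heptan-2-one (target locants 4R,6R,7R)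
Conditions: Dess–Martin periodinane, NaHCO3, CH2Cl2, 0 → 20 °C
Reagents that add atoms: none
Why: Dess–Martin oxidation under bicarbonate buffering converts the secondary chlorohydrin into the α-chloro ketone without base or strong acid, so the C3 epimers converge and the C4 stereocentre should be retained.

Step 12
Reactants: 14 (3R,5R,6R)-6-bromo-3,7-dichloro-6-methyl-5-(triethylsilyloxy)heptan-2-one; 15 ethynyltrimethylsilane
Product: 18 (3S,4S,6R,7R)-7-bromo-8-chloro-3,4-epoxy-3,7-dimethyl-6-(triethylsilyloxy)-1-(trimethylsilyl)oct-1-yne, via lithium trimethylsilylacetylide 16 (not isolated), via lithium chlorohydrin alkoxide 17 (not isolated)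
Conditions: 15 (1.4 equiv), n-BuLi (1.3 equiv), THF, −78 °C; add 14, −78 °C; then DMPU, −78 → 20 °C
Reagents that add atoms: none
Why: Acetylide 16 adds to the C3 carbonyl of 14 in the arrangement that opposes the C4–Cl and C=O dipoles and approaches past C4–H instead of C5, giving the (3S,4R) tertiary alkoxide 17, whose oxygen on warming displaces chloride from C4 with inversion. The closest known reaction type is the Cornforth-selective addition (the polar Felkin–Anh model predicts the same isomer) of lithium acetylides to α-chloro carbonyl compounds, followed by Williamson-type closure of the chlorohydrin alkoxide. The oxirane ring closes in the 3-exo-tet mode, the C7 bromide and C8 chloride being out of reach (six- and seven-membered closures at hindered carbons). The new stereocentre C3 is controlled by the neighbouring C4 stereocentre through dipole minimisation and the size difference between H and C5, and C4 is inverted stereospecifically, which puts C5 cis to the C3 methyl. The step needs one ketone face and addition faster than enolisation; the non-chelating lithium counter-ion in THF at −78 °C and the small, weakly basic sp nucleophile attacking an activated α-chloro ketone should secure both. The C6 triethylsilyl ether prevents a second alkoxide that would expel the C7 bromide, and DMPU speeds the closure so that silyl transfer to the C3 oxygen should not compete.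

Step 13
Reactants: 18 (3S,4S,6R,7R)-7-bromo-8-chloro-3,4-epoxy-3,7-dimethyl-6-(triethylsilyloxy)-1-(trimethylsilyl)oct-1-yne
Product: 19 (3S,4S,6R,7R)-1,7-dibromo-8-chloro-3,4-epoxy-3,7-dimethyl-6-(triethylsilyloxy)oct-1-yne
Conditions: NBS, AgNO3 (10 mol %), acetone, 20 °C, dark
Reagents that add atoms: N-bromosuccinimide, O=C1CCC(=O)N1Br
Why: Silver-catalysed bromodesilylation of an alkynylsilane (a silver acetylide is formed and brominated by N-bromosuccinimide) is a known direct exchange that should spare the oxirane and the silyl ether, the tertiary bromide being deactivated towards silver-assisted ionisation by its β-chloro and β-silyloxy groups and the silver being used only in catalytic amount.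

Step 14
Reactants: 19 (3S,4S,6R,7R)-1,7-dibromo-8-chloro-3,4-epoxy-3,7-dimethyl-6-(triethylsilyloxy)oct-1-yne
Product: 20 (1Z,3R,4S,6R,7R)-1,7-dibromo-2,8-dichloro-3,4-epoxy-3,7-dimethyl-6-(triethylsilyloxy)oct-1-ene
Conditions: Pd(OAc)2 (5 mol %), LiCl, AcOH (10 equiv), MeCN, 20 °C
Reagents that add atoms: lithium chloride, [Li+].[Cl-]
Why: Palladium-catalysed hydrochlorination of a 1-bromoalkyne: chloride attacks C2 of the alkyne bound to divalent palladium from the face opposite the metal (anti-chloropalladation, with the metal on the bromine-bearing carbon) and acetic acid then cleaves the C1–Pd bond with retention, so H and Cl end up trans, that is Cl cis to Br as in the (Z)-alkene, while the small excess of acid in acetonitrile and a short reaction time are meant to spare the oxirane.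

Step 15
Reactants: 20 (1Z,3R,4S,6R,7R)-1,7-dibromo-2,8-dichloro-3,4-epoxy-3,7-dimethyl-6-(triethylsilyloxy)oct-1-ene
Product: 21 (1Z,3R,4S,6R,7R)-1,7-dibromo-2,8-dichloro-3,4-epoxy-3,7-dimethyloct-1-en-6-ol
Conditions: HF·pyridine, pyridine, THF, 0 °C
Reagents that add atoms: none
Why: Fluoride-mediated cleavage of the triethylsilyl ether with pyridine-buffered HF·pyridine is close to neutral, generates no C6 alkoxide (which would close onto C7), and should leave the oxirane and the vinyl dihalide intact.

Compound list
1 | methyl 4-oxobutanoate | COC(=O)CCC=O | starting material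
2 | 2-(triphenylphosphoranylidene)propanal | CC(C=O)=P(c1ccccc1)(c1ccccc1)c1ccccc1 | starting material
3 | methyl (4E)-5-methyl-6-oxohex-4-enoate | COC(=O)CC/C=C(\C)C=O | intermediate
4 | methyl (4E)-6-hydroxy-5-methylhex-4-enoate | COC(=O)CC/C=C(\C)CO | intermediate
5 | methyl (4E)-6-chloro-5-methylhex-4-enoate | COC(=O)CC/C=C(\C)CCl | intermediate
6 | (4E)-6-chloro-5-methylhex-4-enoic acid | OC(=O)CC/C=C(\C)CCl | intermediate
7 | (5R)-5-[(2R)-2-bromo-1-chloropropan-2-yl]oxolan-2-one | C[C@](Br)(CCl)[C@H]1CCC(=O)O1 | intermediate
8 | (4R,5R)-5-bromo-6-chloro-4-hydroxy-N-methoxy-N,5-dimethylhexanamide | C[C@](Br)(CCl)[C@H](O)CCC(=O)N(C)OC | intermediate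
9 | (4R,5R)-5-bromo-6-chloro-N-methoxy-N,5-dimethyl-4-(triethylsilyloxy)hexanamide | C[C@](Br)(CCl)[C@H](O[Si](CC)(CC)CC)CCC(=O)N(C)OC | intermediate
10 | (4R,5R)-5-bromo-6-chloro-5-methyl-4-(triethylsilyloxy)hexanal | C[C@](Br)(CCl)[C@H](O[Si](CC)(CC)CC)CCC=O | intermediate
11 | (2R,4R,5R)-5-bromo-2,6-dichloro-5-methyl-4-(triethylsilyloxy)hexanal | C[C@](Br)(CCl)[C@H](O[Si](CC)(CC)CC)C[C@@H](Cl)C=O | intermediate
12 | methylmagnesium bromide | C[Mg]Br | starting material
13 | (3R,5R,6R)-6-bromo-3,7-dichloro-6-methyl-5-(triethylsilyloxy)heptan-2-ol, both C2 epimers | C[C@](Br)(CCl)[C@H](O[Si](CC)(CC)CC)C[C@@H](Cl)C(C)O | intermediate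
14 | (3R,5R,6R)-6-bromo-3,7-dichloro-6-methyl-5-(triethylsilyloxy)heptan-2-one (C6-silylated α-chloro methyl ketone) | C[C@](Br)(CCl)[C@H](O[Si](CC)(CC)CC)C[C@@H](Cl)C(C)=O | intermediate
15 | ethynyltrimethylsilane | C#C[Si](C)(C)C | starting material
16 | lithium trimethylsilylacetylide | [Li]C#C[Si](C)(C)C | intermediate (formed in the flask, not isolated)
17 | lithium (3S,4R,6R,7R)-7-bromo-4,8-dichloro-3,7-dimethyl-6-(triethylsilyloxy)-1-(trimethylsilyl)oct-1-yn-3-olate | C[C@](Br)(CCl)[C@H](O[Si](CC)(CC)CC)C[C@@H](Cl)[C@@](C)(O[Li])C#C[Si](C)(C)C | intermediate (formed in the flask, not isolated)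
18 | (3S,4S,6R,7R)-7-bromo-8-chloro-3,4-epoxy-3,7-dimethyl-6-(triethylsilyloxy)-1-(trimethylsilyl)oct-1-yne | C[C@](Br)(CCl)[C@H](O[Si](CC)(CC)CC)C[C@@H]1O[C@@]1(C)C#C[Si](C)(C)C | intermediate
19 | (3S,4S,6R,7R)-1,7-dibromo-8-chloro-3,4-epoxy-3,7-dimethyl-6-(triethylsilyloxy)oct-1-yne | C[C@](Br)(CCl)[C@H](O[Si](CC)(CC)CC)C[C@@H]1O[C@@]1(C)C#CBr | intermediate
20 | (1Z,3R,4S,6R,7R)-1,7-dibromo-2,8-dichloro-3,4-epoxy-3,7-dimethyl-6-(triethylsilyloxy)oct-1-ene | C[C@](Br)(CCl)[C@H](O[Si](CC)(CC)CC)C[C@@H]1O[C@@]1(C)/C(Cl)=C/Br | intermediate
21 | (1Z,3R,4S,6R,7R)-1,7-dibromo-2,8-dichloro-3,4-epoxy-3,7-dimethyloct-1-en-6-ol | C[C@](Br)(CCl)[C@H](O)C[C@@H]1O[C@@]1(C)/C(Cl)=C/Br | target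

Total step count: 15. Longest linear sequence: 15 steps (1 to 21).

Steps most likely to fail

1. Step 12. What may go wrong: incomplete facial discrimination at the ketone (the C3 methyl lies next to the C4–Cl bond in the dipole-opposed arrangement, and H versus CH2 is a small size difference), enolisation of the α-chloro ketone by the acetylide, or slow ring closure that lets silyl transfer compete. Fallback, setting out from aldehyde 10 and returning at bromoalkyne 19: the oxirane is made by reagent-controlled epoxidation instead of substrate-controlled carbonyl addition. Aldehyde 10 is converted with Me3SiCl, Et3N and NaI in MeCN into its trimethylsilyl enol ether F1, and ozonolysis (O3, CH2Cl2, −78 °C, then PPh3) removes the old C3 to give the one-carbon-shorter aldehyde F2. Wittig reaction with ethyl 2-(triphenylphosphoranylidene)propanoate should give the (E)-enoate F3, which carries the new C4=C3 bond, the C3 methyl and C2; iBu2AlH should reduce it to the (E)-allylic alcohol F4. Sharpless epoxidation (Ti(OiPr)4, L-(+)-diethyl tartrate, tBuOOH, 4 Å sieves, −20 °C) should then give the (3S,4S) epoxy alcohol F5 with C5 cis to the methyl. Dess–Martin oxidation should give the epoxy aldehyde F6, the Ohira–Bestmann reagent (dimethyl (1-diazo-2-oxopropyl)phosphonate, K2CO3, MeOH) the terminal alkynyl epoxide F7, and NBS with AgNO3 (10 mol %) in acetone then gives 19.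

2. Step 14. What may go wrong: opening of the oxirane by chloride in the acidic medium while the alkyne is being hydrochlorinated, or partial loss of the silyl ether. Fallback, setting out from 19 and returning at 20: the oxirane is no longer shielded from the medium but deliberately carried through it in ring-opened form. With excess LiCl in neat AcOH and Pd(OAc)2 the alkyne is hydrochlorinated and the oxirane is opened by chloride at the secondary C4 with inversion. This should give the chlorohydrin (1Z,3R,4R,6R,7R)-1,7-dibromo-2,4,8-trichloro-3,7-dimethyl-6-(triethylsilyloxy)oct-1-en-3-ol F8, which has the same C3–O/C4–Cl arrangement as intermediate 17. K2CO3 in MeOH at 0 °C then re-closes the ring with a second inversion at C4 and returns 20.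

3. Step 5. What may go wrong: insufficient enantiofacial discrimination by the alkaloid catalyst on an aliphatic trisubstituted alkene that carries an allylic chloride. Fallback, setting out from 6 and returning at 7: enantiocontrol is replaced by resolution. Uncatalysed bromolactonisation (NBS, NaHCO3, CH2Cl2, 0 °C) is still anti and 5-exo and should give lactone 7 together with its enantiomer, (5S)-5-[(2S)-2-bromo-1-chloropropan-2-yl]oxolan-2-one F9. Preparative chromatography on a cellulose-based chiral stationary phase separates the two and returns enantiopure 7.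

Further compounds
F1 | step 12 | (4R,5R)-5-bromo-6-chloro-5-methyl-4-(triethylsilyloxy)-1-(trimethylsilyloxy)hex-1-ene (E/Z mixture) | C[C@](Br)(CCl)[C@H](O[Si](CC)(CC)CC)CC=CO[Si](C)(C)C
F2 | step 12 | (3R,4R)-4-bromo-5-chloro-4-methyl-3-(triethylsilyloxy)pentanal | C[C@](Br)(CCl)[C@H](O[Si](CC)(CC)CC)CC=O
F3 | step 12 | ethyl (2E,5R,6R)-6-bromo-7-chloro-2,6-dimethyl-5-(triethylsilyloxy)hept-2-enoate | C[C@](Br)(CCl)[C@H](O[Si](CC)(CC)CC)C/C=C(\C)C(=O)OCC
F4 | step 12 | (2E,5R,6R)-6-bromo-7-chloro-2,6-dimethyl-5-(triethylsilyloxy)hept-2-en-1-ol | C[C@](Br)(CCl)[C@H](O[Si](CC)(CC)CC)C/C=C(\C)CO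
F5 | step 12 | [(2S,3S)-3-[(2R,3R)-3-bromo-4-chloro-3-methyl-2-(triethylsilyloxy)butyl]-2-methyloxiran-2-yl]methanol | C[C@](Br)(CCl)[C@H](O[Si](CC)(CC)CC)C[C@@H]1O[C@@]1(C)CO
F6 | step 12 | (2R,3S)-3-[(2R,3R)-3-bromo-4-chloro-3-methyl-2-(triethylsilyloxy)butyl]-2-methyloxirane-2-carbaldehyde | C[C@](Br)(CCl)[C@H](O[Si](CC)(CC)CC)C[C@@H]1O[C@@]1(C)C=O
F7 | step 12 | (3S,4S,6R,7R)-7-bromo-8-chloro-3,4-epoxy-3,7-dimethyl-6-(triethylsilyloxy)oct-1-yne | C[C@](Br)(CCl)[C@H](O[Si](CC)(CC)CC)C[C@@H]1O[C@@]1(C)C#C
F8 | step 14 | (1Z,3R,4R,6R,7R)-1,7-dibromo-2,4,8-trichloro-3,7-dimethyl-6-(triethylsilyloxy)oct-1-en-3-ol | C[C@](Br)(CCl)[C@H](O[Si](CC)(CC)CC)C[C@@H](Cl)[C@@](C)(O)/C(Cl)=C/Br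
F9 | step 5 | (5S)-5-[(2S)-2-bromo-1-chloropropan-2-yl]oxolan-2-one | C[C@@](Br)(CCl)[C@@H]1CCC(=O)O1
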